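## Retrosynthetic overview

1. The C41 polyene is cut at C11=C12 (formed last) and C11'=C12' into cyclopentane C15 phosphonium salt 16, C10 dialdehyde 20 and the pseudoionone-derived C15 salt 19 (two Wittig olefinations).
2. Salt 16 comes from C13 enone 12 (vinyl Grignard, then PPh3·HBr), 12 from vinylcyclopentane 11 by cross-metathesis, 11 from the C7 methyl ketone through its enol triflate, and the C1 methyl ether from Markovnikov hydromethoxylation of an isopropenyl group.
3. Feature used: the only ring, cyclopentane C2–C3–C4–C5–C6, carries the contiguous stereocentres C2 (bearing the three-carbon C1 unit), C6 (bearing C7) and C5 (methyl carbinol). With C7 as an acyl carbon, C5–OH/C7=O is an aldol pair and C1–C2 is the β-bond of an enone.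
4. Key disconnection: C1–C2 and C5–C6 in one operation, a rhodium–BINAP isopropenyl conjugate addition/aldol cyclisation of achiral (3E)-oct-3-ene-2,7-dione 3, itself made by cross-metathesis of hex-5-en-2-one and but-3-en-2-one.
5. Ring order: the cyclopentane is the only ring and is closed in step 2.

Key step: step 2

Assumption: atoms are numbered as in carotenoids (C1–C15 from the cyclopentane end, C1'–C15' from the acyclic end); the target is (2R,5R,6S), with C5–OH cis to the C7 chain and the C1 unit trans to it.
Assumption: pseudoionone 17 is used as its (3E,5E) isomer; Z isomers along the chain are expected to be removed at the crystalline salts and by the thermal equilibrations after each Wittig step.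

## Route

Step 1
Reactants: 1 hex-5-en-2-one; 2 but-3-en-2-one
Product: 3 (3E)-oct-3-ene-2,7-dione
Conditions: second-generation Hoveyda–Grubbs catalyst (2 mol%), 2 (3 equiv), CH2Cl2, 40 °C
Reagents that add atoms: none
Why: Olefin cross-metathesis of a terminal alkene with an electron-poor vinyl ketone is cross-selective because the enone homodimerises slowly, ethene leaves the flask and the conjugated E double bond forms under thermodynamic control.

Step 2
Reactants: 3 (3E)-oct-3-ene-2,7-dione; 4 isopropenylboronic acid pinacol ester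
Product: 6 1-[(1S,2R,5R)-2-hydroxy-2-methyl-5-(prop-1-en-2-yl)cyclopentyl]ethan-1-one, via Z rhodium enolate 5 (not isolated)
Conditions: [Rh(cod)Cl]2 (2.5 mol%), (S)-BINAP (7.5 mol%), KOH (10 mol%), H2O (5 equiv), 4 (2 equiv), 1,4-dioxane, 95 °C
Reagents that add atoms: none
Why: The BINAP-bound hydroxo complex of monovalent rhodium takes the isopropenyl group from boron, the alkenylrhodium species inserts the s-cis enone of 3 to form C1–C2 and the Z oxygen-bound rhodium enolate 5, this enolate adds to the C5 ketone through a chair Zimmerman–Traxler transition state to form C5–C6, and water releases the tertiary alkoxide and regenerates Rh–OH. The closest known reaction type is the rhodium–BINAP tandem conjugate addition–aldol cyclisation of keto-enones with arylboronic acids, together with the established use of alkenylboron donors in rhodium-catalysed 1,4-addition; the isopropenyl donor extends the tandem to a 1-substituted alkenyl group. The cyclopentane (C2, C3, C4, C5, C6) is closed in a 5-(enolexo)-exo-trig aldol. C2 is set by the ligand: (S)-BINAP is chosen because rhodium–BINAP 1,4-additions to acyclic E acceptors are understood to deliver the carbon group to the α-si face, which here corresponds to 2R (the sense is to be checked by correlation and the antipodal ligand used if it proves reversed); C6 and C5 follow from the chair, in which the Z enolate and the tether place the acyl group cis to the new hydroxyl and trans to the C2 substituent. The step needs the alkenylrhodium to add to the enone and not to either ketone, and needs the aldol to outrun both protonation of 5 and base-induced Michael cyclisation of 3; the single enone per molecule, the five-membered exo geometry, catalytic KOH and a small measured amount of water should secure this.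

Step 3
Reactants: 6 1-[(1S,2R,5R)-2-hydroxy-2-methyl-5-(prop-1-en-2-yl)cyclopentyl]ethan-1-one
Product: 7 1-[(1S,2R,5R)-2-hydroxy-5-(2-methoxypropan-2-yl)-2-methylcyclopentyl]ethan-1-one
Conditions: Co(salen) [divalent cobalt; salen = N,N'-bis(3,5-di-tert-butylsalicylidene)-1,2-cyclohexanediamine dianion] (5 mol%), N-fluoro-2,4,6-trimethylpyridinium tetrafluoroborate (1.5 equiv), PhSiH3 (1.5 equiv), MeOH, 0 °C to rt
Reagents that add atoms: methanol, CO
Why: Cobalt-hydride hydrogen-atom-transfer hydroalkoxylation (Mukaiyama-type, oxidative variant) puts H on the CH2 terminus and, after oxidation of the tertiary C1 radical at cobalt, methanol on C1 with Markovnikov regiochemistry; C1 carries two methyl groups so no stereocentre arises, and the C5 hydroxyl, trans to the side chain across the ring, cannot reach C1.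

Step 4
Reactants: 7 1-[(1S,2R,5R)-2-hydroxy-5-(2-methoxypropan-2-yl)-2-methylcyclopentyl]ethan-1-one
Product: 8 1-[(1S,2R,5R)-5-(2-methoxypropan-2-yl)-2-methyl-2-(triethylsilyloxy)cyclopentyl]ethan-1-one
Conditions: Et3SiOTf (1.5 equiv), 2,6-lutidine (3 equiv), CH2Cl2, −78 to 0 °C
Reagents that add atoms: triethylsilyl trifluoromethanesulfonate, CC[Si](CC)(CC)OS(=O)(=O)C(F)(F)F
Why: Silyl triflate silylation of the tertiary alcohol under 2,6-lutidine buffering masks the aldol hydroxyl so that the strong base of step 5 cannot trigger retro-aldol cleavage, and no stereocentre is touched.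

Step 5
Reactants: 8 1-[(1S,2R,5R)-5-(2-methoxypropan-2-yl)-2-methyl-2-(triethylsilyloxy)cyclopentyl]ethan-1-one
Product: 10 1-[(1S,2R,5R)-5-(2-methoxypropan-2-yl)-2-methyl-2-(triethylsilyloxy)cyclopentyl]ethenyl trifluoromethanesulfonate, via potassium enolate 9 (not isolated)
Conditions: KN(SiMe3)2 (1.2 equiv), THF, −78 °C; then PhNTf2 (1.3 equiv), −78 to −20 °C
Reagents that add atoms: N-phenylbis(trifluoromethanesulfonimide), O=S(=O)(N(c1ccccc1)S(=O)(=O)C(F)(F)F)C(F)(F)F
Why: Kinetic deprotonation by the bulky amide base occurs at the unhindered methyl group and not at the shielded C6 methine, so the terminal enolate 9 forms without epimerisation at C6 or elimination of the silyloxy group, and O-sulfonylation by the triflimide gives the 1,1-disubstituted alkenyl triflate.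

Step 6
Reactants: 10 1-[(1S,2R,5R)-5-(2-methoxypropan-2-yl)-2-methyl-2-(triethylsilyloxy)cyclopentyl]ethenyl trifluoromethanesulfonate
Product: 11 triethyl{[(1R,2S,3R)-2-ethenyl-3-(2-methoxypropan-2-yl)-1-methylcyclopentyl]oxy}silane
Conditions: Pd(OAc)2 (5 mol%), PPh3 (10 mol%), nBu3N (3 equiv), HCO2H (2 equiv), DMF, 60 °C
Reagents that add atoms: none
Why: Palladium-catalysed formate reduction of an alkenyl triflate: zerovalent palladium inserts into the C–O bond, formate exchanges for triflate and loses CO2, and reductive elimination of the palladium hydride leaves the vinyl group (C7=C8) with C6 untouched.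

Step 7
Reactants: 11 triethyl{[(1R,2S,3R)-2-ethenyl-3-(2-methoxypropan-2-yl)-1-methylcyclopentyl]oxy}silane; 2 but-3-en-2-one
Product: 12 (3E)-4-[(1S,2R,5R)-5-(2-methoxypropan-2-yl)-2-methyl-2-(triethylsilyloxy)cyclopentyl]but-3-en-2-one
Conditions: second-generation Hoveyda–Grubbs catalyst (5 mol%), 2 (5 equiv), CH2Cl2, 40 °C
Reagents that add atoms: none
Why: Cross-metathesis of the monosubstituted alkene with excess vinyl ketone should give the conjugated E enone (C7=C8–C9=O), the phosphine-free ruthenium carbene tolerating the ether and the silyl ether.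

Step 8
Reactants: 12 (3E)-4-[(1S,2R,5R)-5-(2-methoxypropan-2-yl)-2-methyl-2-(triethylsilyloxy)cyclopentyl]but-3-en-2-one; 13 vinylmagnesium bromide
Product: 14 (4E)-5-[(1S,2R,5R)-5-(2-methoxypropan-2-yl)-2-methyl-2-(triethylsilyloxy)cyclopentyl]-3-methylpenta-1,4-dien-3-ol (both C3 epimers)
Conditions: 13 (1.5 equiv), THF, −78 to 0 °C; aq NH4Cl
Reagents that add atoms: none
Why: Grignard 1,2-addition of the vinyl group to the methyl ketone at low temperature gives the tertiary bis-allylic alcohol; the new carbinol centre (C9) forms without control and is erased in step 10.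

Step 9
Reactants: 14 (4E)-5-[(1S,2R,5R)-5-(2-methoxypropan-2-yl)-2-methyl-2-(triethylsilyloxy)cyclopentyl]-3-methylpenta-1,4-dien-3-ol
Product: 15 (1R,2S,3R)-2-[(1E)-3-hydroxy-3-methylpenta-1,4-dien-1-yl]-3-(2-methoxypropan-2-yl)-1-methylcyclopentan-1-ol (both carbinol epimers of the side chain)
Conditions: nBu4NF (2 equiv), THF, rt to 40 °C
Reagents that add atoms: none
Why: Fluoride-induced desilylation frees the C5 hydroxyl at a stage where no carbonyl group is present, so the basic fluoride cannot cause elimination or retro-aldol-type cleavage.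

Step 10
Reactants: 15 (1R,2S,3R)-2-[(1E)-3-hydroxy-3-methylpenta-1,4-dien-1-yl]-3-(2-methoxypropan-2-yl)-1-methylcyclopentan-1-ol
Product: 16 {(2E,4E)-5-[(1S,2R,5R)-2-hydroxy-5-(2-methoxypropan-2-yl)-2-methylcyclopentyl]-3-methylpenta-2,4-dien-1-yl}triphenylphosphonium bromide
Conditions: PPh3·HBr (1.05 equiv), MeOH, 0 °C to rt; trituration with EtOAc/Et2O
Reagents that add atoms: triphenylphosphine hydrobromide, [Br-].[PH+](c1ccccc1)(c1ccccc1)c1ccccc1
Why: Acid-induced ionisation of the tertiary bis-allylic alcohol gives a pentadienyl cation that triphenylphosphine captures irreversibly at the unhindered primary terminus C11 (allylic transposition, the standard vinyl carbinol to C15 Wittig salt conversion), the 9E trisubstituted alkene being thermodynamically preferred; water is the only by-product and methanol as solvent returns the methyl ether should C1 exchange.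

Step 11
Reactants: 17 pseudoionone; 13 vinylmagnesium bromide
Product: 18 (4E,6E)-3,7,11-trimethyldodeca-1,4,6,10-tetraen-3-ol (racemic)
Conditions: 13 (1.3 equiv), THF, −20 to 0 °C; aq NH4Cl
Reagents that add atoms: none
Why: Grignard 1,2-addition to the dienone carbonyl, as in step 8, gives the tertiary vinyl carbinol whose stereocentre is lost in step 12.

Step 12
Reactants: 18 (4E,6E)-3,7,11-trimethyldodeca-1,4,6,10-tetraen-3-ol
Product: 19 [(2E,4E,6E)-3,7,11-trimethyldodeca-2,4,6,10-tetraen-1-yl]triphenylphosphonium bromide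
Conditions: PPh3·HBr (1.05 equiv), MeOH, rt; crystallisation
Reagents that add atoms: triphenylphosphine hydrobromide, [Br-].[PH+](c1ccccc1)(c1ccccc1)c1ccccc1
Why: The same acid-induced allylic transposition with phosphine capture at the primary terminus as in step 10, here on the acyclic trienyl carbinol, with water as the only by-product.

Step 13
Reactants: 19 [(2E,4E,6E)-3,7,11-trimethyldodeca-2,4,6,10-tetraen-1-yl]triphenylphosphonium bromide; 20 (2E,4E,6E)-2,7-dimethylocta-2,4,6-trienedial
Product: 22 (2E,4E,6E,8E,10E,12E,14E)-2,7,11,15,19-pentamethylicosa-2,4,6,8,10,12,14,18-octaenal (apo-12'-lycopenal), via phosphorus ylide 21 (not isolated)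
Conditions: 20 (2.5 equiv), NaOMe (1.1 equiv, slow addition), CH2Cl2/MeOH, 0 °C to rt, dark; then heptane, 80 °C; chromatography with recovery of 20
Reagents that add atoms: none
Why: Wittig olefination by the semi-stabilised allylic ylide 21, generated slowly in the presence of excess symmetrical dialdehyde so that mono-olefination prevails, forms C11'=C12', and heating equilibrates the unhindered disubstituted Z alkene to E.

Step 14
Reactants: 16 {(2E,4E)-5-[(1S,2R,5R)-2-hydroxy-5-(2-methoxypropan-2-yl)-2-methylcyclopentyl]-3-methylpenta-2,4-dien-1-yl}triphenylphosphonium bromide; 22 apo-12'-lycopenal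
Product: 24 (2R,5R,6S)-1-methoxy-2,6-cyclolycopen-5-ol [(1R,2S,3R)-3-(2-methoxypropan-2-yl)-1-methyl-2-[(1E,3E,5E,7E,9E,11E,13E,15E,17E,19E)-3,7,12,16,20,24-hexamethylpentacosa-1,3,5,7,9,11,13,15,17,19,23-undecaen-1-yl]cyclopentan-1-ol], via phosphorus ylide 23 (not isolated)
Conditions: NaOMe (1.2 equiv), CH2Cl2/MeOH, 0 °C to rt, dark, argon; then heptane, 80 °C; crystallisation
Reagents that add atoms: none
Why: Wittig olefination forms C11=C12 and completes the C40 chain; the tertiary hydroxyl tolerates methoxide, the ring stereocentres are remote from the reacting centre, and thermal equilibration should convert the 11Z isomer into the all-E polyene.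

## Compound list

1 | hex-5-en-2-one | CC(=O)CCC=C | starting material
2 | but-3-en-2-one | CC(=O)C=C | starting material
3 | (3E)-oct-3-ene-2,7-dione | CC(=O)/C=C/CCC(C)=O | intermediate
4 | 4,4,5,5-tetramethyl-2-(prop-1-en-2-yl)-1,3,2-dioxaborolane (isopropenylboronic acid pinacol ester) | CC(=C)B1OC(C)(C)C(C)(C)O1 | starting material
5 | rhodium (2Z,4R)-7-oxo-4-(prop-1-en-2-yl)oct-2-en-2-olate (BINAP on rhodium not drawn) | CC(=C)[C@H](CCC(C)=O)/C=C(/C)O[Rh] | intermediate (not isolated)
6 | 1-[(1S,2R,5R)-2-hydroxy-2-methyl-5-(prop-1-en-2-yl)cyclopentyl]ethan-1-one (acetyl cis to OH; trans to isopropenyl) | CC(=C)[C@@H]1CC[C@@](C)(O)[C@H]1C(C)=O | intermediate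
7 | 1-[(1S,2R,5R)-2-hydroxy-5-(2-methoxypropan-2-yl)-2-methylcyclopentyl]ethan-1-one | COC(C)(C)[C@@H]1CC[C@@](C)(O)[C@H]1C(C)=O | intermediate
8 | 1-[(1S,2R,5R)-5-(2-methoxypropan-2-yl)-2-methyl-2-(triethylsilyloxy)cyclopentyl]ethan-1-one | COC(C)(C)[C@@H]1CC[C@@](C)(O[Si](CC)(CC)CC)[C@H]1C(C)=O | intermediate
9 | potassium 1-[5-(2-methoxypropan-2-yl)-2-methyl-2-(triethylsilyloxy)cyclopentyl]ethen-1-olate (terminal enolate of 8; ring configuration as in 8) | COC(C)(C)[C@@H]1CC[C@@](C)(O[Si](CC)(CC)CC)[C@H]1C(=C)[O-].[K+] | intermediate (not isolated)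
10 | 1-[(1S,2R,5R)-5-(2-methoxypropan-2-yl)-2-methyl-2-(triethylsilyloxy)cyclopentyl]ethenyl trifluoromethanesulfonate | COC(C)(C)[C@@H]1CC[C@@](C)(O[Si](CC)(CC)CC)[C@H]1C(=C)OS(=O)(=O)C(F)(F)F | intermediate
11 | triethyl{[(1R,2S,3R)-2-ethenyl-3-(2-methoxypropan-2-yl)-1-methylcyclopentyl]oxy}silane | COC(C)(C)[C@@H]1CC[C@@](C)(O[Si](CC)(CC)CC)[C@H]1C=C | intermediate
12 | (3E)-4-[(1S,2R,5R)-5-(2-methoxypropan-2-yl)-2-methyl-2-(triethylsilyloxy)cyclopentyl]but-3-en-2-one | COC(C)(C)[C@@H]1CC[C@@](C)(O[Si](CC)(CC)CC)[C@H]1/C=C/C(C)=O | intermediate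
13 | vinylmagnesium bromide | C=C[Mg]Br | starting material
14 | (4E)-5-[(1S,2R,5R)-5-(2-methoxypropan-2-yl)-2-methyl-2-(triethylsilyloxy)cyclopentyl]-3-methylpenta-1,4-dien-3-ol (both C3 epimers) | COC(C)(C)[C@@H]1CC[C@@](C)(O[Si](CC)(CC)CC)[C@H]1/C=C/C(C)(O)C=C | intermediate
15 | (1R,2S,3R)-2-[(1E)-3-hydroxy-3-methylpenta-1,4-dien-1-yl]-3-(2-methoxypropan-2-yl)-1-methylcyclopentan-1-ol (both side-chain carbinol epimers) | COC(C)(C)[C@@H]1CC[C@@](C)(O)[C@H]1/C=C/C(C)(O)C=C | intermediate
16 | {(2E,4E)-5-[(1S,2R,5R)-2-hydroxy-5-(2-methoxypropan-2-yl)-2-methylcyclopentyl]-3-methylpenta-2,4-dien-1-yl}triphenylphosphonium bromide | COC(C)(C)[C@@H]1CC[C@@](C)(O)[C@H]1/C=C/C(C)=C/C[P+](c1ccccc1)(c1ccccc1)c1ccccc1.[Br-] | intermediate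
17 | pseudoionone, (3E,5E)-6,10-dimethylundeca-3,5,9-trien-2-one | CC(C)=CCC/C(C)=C/C=C/C(C)=O | starting material
18 | (4E,6E)-3,7,11-trimethyldodeca-1,4,6,10-tetraen-3-ol (racemic) | CC(C)=CCC/C(C)=C/C=C/C(C)(O)C=C | intermediate
19 | [(2E,4E,6E)-3,7,11-trimethyldodeca-2,4,6,10-tetraen-1-yl]triphenylphosphonium bromide | CC(C)=CCC/C(C)=C/C=C/C(C)=C/C[P+](c1ccccc1)(c1ccccc1)c1ccccc1.[Br-] | intermediate
20 | (2E,4E,6E)-2,7-dimethylocta-2,4,6-trienedial (C10 dialdehyde) | O=C/C(C)=C/C=C/C=C(C)/C=O | starting material
21 | triphenyl[(2E,4E,6E)-3,7,11-trimethyldodeca-2,4,6,10-tetraen-1-ylidene]-λ5-phosphane | CC(C)=CCC/C(C)=C/C=C/C(C)=C/C=P(c1ccccc1)(c1ccccc1)c1ccccc1 | intermediate (not isolated)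
22 | (2E,4E,6E,8E,10E,12E,14E)-2,7,11,15,19-pentamethylicosa-2,4,6,8,10,12,14,18-octaenal (apo-12'-lycopenal) | O=C/C(C)=C/C=C/C=C(C)/C=C/C=C(C)/C=C/C=C(\C)CCC=C(C)C | intermediate
23 | {(2E,4E)-5-[(1S,2R,5R)-2-hydroxy-5-(2-methoxypropan-2-yl)-2-methylcyclopentyl]-3-methylpenta-2,4-dien-1-ylidene}triphenyl-λ5-phosphane | COC(C)(C)[C@@H]1CC[C@@](C)(O)[C@H]1/C=C/C(C)=C/C=P(c1ccccc1)(c1ccccc1)c1ccccc1 | intermediate (not isolated)
24 | (2R,5R,6S)-1-methoxy-2,6-cyclolycopen-5-ol, all-E (CNP0380368.2) | COC(C)(C)[C@@H]1CC[C@@](C)(O)[C@H]1/C=C/C(C)=C/C=C/C(C)=C/C=C/C=C(C)/C=C/C=C(C)/C=C/C=C(\C)CCC=C(C)C | target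

## Count and risks

Total: 14 steps. Longest linear sequence: 11 steps (steps 1 to 10, then step 14); steps 11 to 13 form the convergent branch.

Risk 1, step 2. Transfer of the 1-substituted alkenyl group from the pinacol boronate to rhodium may be slow, so that protodeboronation of 4 and base-induced intramolecular Michael cyclisation of 3 consume the partners; facial discrimination by the ligand may also be insufficient. The fallback replaces catalysis by the chiral pool. It does not set out from a numbered compound but from commercial (R)-(+)-α-terpineol F1, and it comes back to the route at compound 12. O-Methylation (NaH, MeI, THF) would give the methyl ether F2. Ozonolysis of its only alkene (O3, CH2Cl2/MeOH, −78 °C; Me2S) would give the keto aldehyde F3, whose stereocentre becomes C2 with the required R configuration. An amine-catalysed enamine aldol (pyrrolidine/AcOH or proline, rt) of the aldehyde α-carbon onto the methyl ketone would close the same cyclopentane as the hydroxy aldehyde F4; under equilibrating conditions the formyl group should settle trans to the C2 substituent and trans to the C5 methyl, and any C5 epimer would be removed by chromatography. Wittig reaction with Ph3P=CHC(O)CH3 would give the hydroxy enone F5, and silylation (Et3SiOTf, 2,6-lutidine) returns to 12, so that steps 3 to 7 are bypassed.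

Risk 2, step 7. Initiation and turnover at the vinyl group may be slow because the allylic methine C6 sits between the quaternary silyloxy carbon and the substituted C2, letting catalyst decomposition and homodimerisation of 2 win. The fallback sets out from compound 11 and comes back at compound 12. Ozonolysis (O3, CH2Cl2, −78 °C; PPh3) would cut the vinyl group to the aldehyde F6, and Wittig reaction with the stabilised ylide Ph3P=CHC(O)CH3 (toluene, 80 °C) would give the E enone 12.

Risk 3, step 3. Hydrogen-atom transfer may lead to alkene isomerisation or reduction instead of ether formation, and the neighbouring ketone oxygen or adventitious water and fluoride may compete with methanol for the C1 cation equivalent. The fallback separates C–O bond formation from methylation; it sets out from compound 6 and comes back at compound 8. Silylation (Et3SiOTf, 2,6-lutidine) would give the silyl ether F7; Mukaiyama hydration (Co(acac)2, PhSiH3, O2, THF/iPrOH) would give the tertiary alcohol F8; O-methylation with MeOTf and 2,6-di-tert-butyl-4-methylpyridine in CH2Cl2, which the ketone tolerates, would give 8.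

Further compounds
F1 | step 2 | 2-[(1R)-4-methylcyclohex-3-en-1-yl]propan-2-ol ((R)-α-terpineol) | CC1=CC[C@@H](CC1)C(C)(C)O
F2 | step 2 | (4R)-4-(2-methoxypropan-2-yl)-1-methylcyclohex-1-ene | CC1=CC[C@@H](CC1)C(C)(C)OC
F3 | step 2 | (3R)-3-(2-methoxypropan-2-yl)-6-oxoheptanal | COC(C)(C)[C@@H](CC=O)CCC(C)=O
F4 | step 2 | (1S,2R,5R)-2-hydroxy-5-(2-methoxypropan-2-yl)-2-methylcyclopentane-1-carbaldehyde | COC(C)(C)[C@@H]1CC[C@@](C)(O)[C@H]1C=O
F5 | step 2 | (3E)-4-[(1S,2R,5R)-2-hydroxy-5-(2-methoxypropan-2-yl)-2-methylcyclopentyl]but-3-en-2-one | COC(C)(C)[C@@H]1CC[C@@](C)(O)[C@H]1/C=C/C(C)=O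
F6 | step 7 | (1S,2R,5R)-5-(2-methoxypropan-2-yl)-2-methyl-2-(triethylsilyloxy)cyclopentane-1-carbaldehyde | COC(C)(C)[C@@H]1CC[C@@](C)(O[Si](CC)(CC)CC)[C@H]1C=O
F7 | step 3 | 1-[(1S,2R,5R)-2-methyl-5-(prop-1-en-2-yl)-2-(triethylsilyloxy)cyclopentyl]ethan-1-one | CC(=C)[C@@H]1CC[C@@](C)(O[Si](CC)(CC)CC)[C@H]1C(C)=O
F8 | step 3 | 1-[(1S,2R,5R)-5-(2-hydroxypropan-2-yl)-2-methyl-2-(triethylsilyloxy)cyclopentyl]ethan-1-one | CC(C)(O)[C@@H]1CC[C@@](C)(O[Si](CC)(CC)CC)[C@H]1C(C)=O
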